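- To whoever takes over this bench: the flask and the earlier runs are below, with what you will be asked.

| setting | south | north-east | flask |
|---|---|---|---|
| substrate | 0.18 M | 0.41 M | 0.27 M |
| reagent | 2 equiv | 2 equiv | 2.00 equiv |
| remark | run made earlier | run made earlier |  |
| time |  |  | 2.5 min |

- south (time / s: other mono adduct / %, first product / %): 15.0: 8, 8; 40.0: 14, 14; 80.0: 18, 16; 120: 22, 21
- north-east (time / s: other mono adduct / %, first product / %): 15.0: 14, 15; 40.0: 22, 24; 80.0: 22, 26; 120: 23, 20

(readings scatter by 2 percentage points)



1. equivalents of reagent to substrate, everything else as given, that leave most other mono adduct at 2.5 min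
2. the amount of other mono adduct then, in percent of the substrate charged
3. the amount of other mono adduct with the amounts as given

- I assumed that, at fixed equivalents, making and using up the other mono adduct each need two partners, so I divided the percent rate by the concentration; what was left depended on one product, the dose40.5 M·s, substrate concentration times time.
- Your flask reaches that dose of 40.5 M·s at 2.5 min, between the north-east readings at 32.8 M·s and 49.2 M·s, which showed 22% and 23% of other mono adduct, so I expected 22.5% when you came.
- Leave the reagent charge alone: the south and north-east runs were both charged at 2 equiv, so I had no reading at another charge to go on, and the dose rule holds at fixed equivalents.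
- The forecast, a little above my figure, gave 23% as charged and 24% at 1.7 equiv, calling it “The optimum is very flat”.
- The flask gave 21.8% as charged, and 21.9% at 1.83 equiv.

    substrate + reagent ⇌ first product (K = 4.00 L mol⁻¹, k = 0.0180 L mol⁻¹ s⁻¹)
    substrate + reagent → other mono adduct (k = 0.0150 L mol⁻¹ s⁻¹)
    reagent + first product → bis adduct (k = 0.0130 L mol⁻¹ s⁻¹)
    reagent + other mono adduct → bis adduct (k = 0.0140 L mol⁻¹ s⁻¹)
    substrate ⇌ dormant form (K = 1.70, k = 0.00380 s⁻¹)
    reagent → decomposition product (k = 3.40 × 10⁻⁵ s⁻¹)

- At its dose of 40.5 M·s the flask had passed the maximum of a consecutive-reaction intermediate: the other mono adduct was made 3.65 times as fast as it was used up at 0.558 min, but that ratio had fallen to 0.800 at 2.50 min. A neighbour flask charged with 0.068 M reached a dose of 10.2 M·s, between the south doses of 7.20 M·s and 14.4 M·s, which read 14% and 18%, and it held 14.8%.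

The numbers in the tables were generated by integration with constants of no real substance; scatter was added.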